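Retrosynthesis: cut the C19 coumarate ester, then the C13–C14 bond of the diene, then the C11–C12 bond, then ring A at C1–C2 and C3–C4 (removing the C2–C3 ethano unit), which leaves a ring B aldehyde–ester that maps onto (R)-carvone.
Enabling feature: in ring A the unsubstituted C2H2–C3H2 unit links C4 and C1, which hang on the adjacent ring B carbons C5 and C10. C4 carries the oxidised carbon C19 (as an ester it makes C4 an enolate carbon) and C1 can be an aldehyde that cannot enolise because C10 is quaternary.
Forward order: ring B comes from carvone (two alkylations at C10, C9 carbonyl to exocyclic methylene, isopropenyl to propanoate); ring A is closed by a two-carbon annulation; then the C9 side chain, the ring B diol, the diene and the C19 ester follow.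
Stereochemistry: C5 from (R)-carvone; C10 by alkylation anti to the isopropenyl group; C4 in the annulation (allylic strain); C9 by α-face hydroboration; C7 and C8 by α-face dihydroxylation.

Key step: step 7

Remark: labdane numbering is used throughout (carvone C1 = C9, C2 = C8, C3 = C7, C4 = C6, C5 = C5, C6 = C10; the isopropenyl carbon = C4). Compounds 8–13 are C4-epimer mixtures that converge in step 7, so C4 is left open in their SMILES. (R)-Carvone, p-coumaric acid and all reagents are taken as commercial.

Step 1
Reactants: 1 (R)-(−)-carvone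
Product: 3 trans-6-methylcarvone, via lithium dienolate 2 (not isolated)
Conditions: LiN(iPr)2, THF, −78 °C; MeI, −78 to 0 °C
Reagents that add atoms: iodomethane CI; lithium diisopropylamide [Li+].CC(C)[N-]C(C)C (lithium only in 2)
Why: Kinetic α'-deprotonation and C-methylation of the cross-conjugated dienolate (enolate alkylation) is standard for carvone; the new centre is planarised again in step 2, so the epimer ratio does not matter.

Step 2
Reactants: 3 trans-6-methylcarvone
Product: 6 acetal ketone (CH(OMe)2 trans to isopropenyl), via lithium enolate 4 (not isolated), via silyl dienol ether 5 (not isolated)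
Conditions: LiN(iPr)2, THF, −78 °C; Me3SiCl; pentane filtration; HC(OMe)3, Me3SiOTf (10 mol%), CH2Cl2, −78 °C
Reagents that add atoms: trimethyl orthoformate COC(OC)OC; chlorotrimethylsilane C[Si](C)(C)Cl (silicon only in 5); lithium diisopropylamide [Li+].CC(C)[N-]C(C)C (lithium only in 4)
Why: Mukaiyama-type acetal aldol of the silyl dienol ether with the dimethoxycarbenium ion should create quaternary C10, the electrophile entering anti to the adjacent isopropenyl group (the usual sense of the second α'-alkylation of carvone), so that C1 is trans and the C10 methyl cis to C4.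

Step 3
Reactants: 6 acetal ketone
Product: 7 triene acetal (C9=CH2)
Conditions: Ph3PCH3Br, KOtBu, toluene, 90 °C
Reagents that add atoms: methyltriphenylphosphonium bromide C[P+](c1ccccc1)(c1ccccc1)c1ccccc1.[Br-]
Why: Wittig methylenation with the salt-free ylide at elevated temperature is known for ketones flanked by a quaternary carbon; it installs C11 and removes the acidic, electrophilic enone before the strong-base step.

Step 4
Reactants: 7 triene acetal
Product: 9 primary alcohol (C19–OH), via B-alkyl-9-BBN 8 (not isolated)
Conditions: 9-BBN (1.1 equiv), THF, 0 °C to rt; NaOH, H2O2, 0 °C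
Reagents that add atoms: hydrogen peroxide OO; 9-borabicyclo[3.3.1]nonane B1C2CCCC1CCC2 (boron only in 8)
Why: Anti-Markovnikov hydroboration–oxidation, in which 9-BBN should prefer the unhindered isolated isopropenyl group over the conjugated exocyclic methylene flanked by quaternary C10 and over the trisubstituted ring alkene.

Step 5
Reactants: 9 primary alcohol
Product: 11 methyl ester, via aldehyde 10 (not isolated)
Conditions: (C5H5NH)2Cr2O7 (6 equiv), MeOH (6 equiv), DMF, rt
Reagents that add atoms: methanol CO
Why: Oxidative esterification of a saturated primary alcohol by dichromate in DMF/MeOH (alcohol to aldehyde to hemiacetal to ester) is a known one-flask conversion and the near-neutral medium should spare the acetal and the diene.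

Step 6
Reactants: 11 methyl ester
Product: 12 aldehyde ester
Conditions: PPTS (cat.), acetone–H2O (10:1), 50 °C
Reagents that add atoms: water O
Why: Mild acid-catalysed acetal hydrolysis should unmask the aldehyde on quaternary C10 without isomerising the exocyclic diene.

Step 7
Reactants: 12 aldehyde ester
Product: 15 bicyclic triene ester, via lithium ester enolate 13 (not isolated), via phosphorus ylide 14 (not isolated)
Conditions: LiN(iPr)2 (1.05 equiv), THF, −78 °C, 30 min; cannulate into CH2=CHPPh3Br (1.5 equiv), THF, −78 °C to rt, then 50 °C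
Reagents that add atoms: vinyltriphenylphosphonium bromide C=C[P+](c1ccccc1)(c1ccccc1)c1ccccc1.[Br-]; lithium diisopropylamide [Li+].CC(C)[N-]C(C)C (lithium only in 13)
Why: The ester enolate 13 adds in Michael fashion to the vinylphosphonium salt to form C3–C4, and the resulting non-stabilised ylide 14 at C2 attacks the aldehyde C1 in an intramolecular Wittig olefination that forms C1=C2 and expels Ph3PO. The closest known reaction type is the Schweizer annulation, in which conjugate addition of an enolate to a vinylphosphonium salt is followed by intramolecular Wittig reaction to give a cycloalkene. Ring A closes as a six-membered ring in the 6-exo-trig mode (ylide carbon onto the exocyclic C=O), and the cis ring alkene is the only possible geometry. The new quaternary centre C4 is set in the Michael step: allylic 1,3-strain holds C5–H in the enolate plane, so the acceptor should approach the face remote from the fully substituted C10, which places the ester axial and cis to the C10 methyl (4α-CH3, 4β-CO2Me), while the trans C5/C10 relationship is already fixed in 12. The step needs C- over O-alkylation, enolisation at C4 only and ylide attack on the aldehyde only; the soft acceptor, the absence of any other acidic C–H (the aldehyde cannot enolise and the ketone is already a methylene) and ring size (attack on the ester would give a four-membered ring) should secure these.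

Step 8
Reactants: 15 bicyclic triene ester
Product: 17 methyl ketone (9α-H), via B-alkyl-9-BBN 16 (not isolated)
Conditions: 9-BBN (1.2 equiv), THF, 0 °C to rt; BrCH2COCH3, potassium 2,6-di-tert-butylphenoxide (from the phenol and KOtBu), THF, 0 °C
Reagents that add atoms: bromoacetone CC(=O)CBr; 9-borabicyclo[3.3.1]nonane B1C2CCCC1CCC2 (boron only in 16)
Why: Hydroboration of the exocyclic methylene from the α face (the β face is blocked by the adjacent axial C10 methyl) should set 9α-H, and base-induced α-alkylation of the bromoketone by the B-alkyl-9-BBN (1,2-migration of the primary alkyl group from boron to carbon) then forms C11–C12 and delivers the C13 methyl ketone.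

Step 9
Reactants: 17 methyl ketone
Product: 18 ring A saturated keto ester
Conditions: H2 (1 atm), RhCl(PPh3)3 (5 mol%), benzene, rt
Reagents that add atoms: none
Why: Homogeneous hydrogenation with RhCl(PPh3)3 should reduce the cis-disubstituted ring A alkene and leave the trisubstituted ring B alkene, as in the selective 1,2-reduction of steroidal 1,4-dien-3-ones.

Step 10
Reactants: 18 keto ester
Product: 19 keto diol (7α,8α)
Conditions: OsO4 (5 mol%), NMO, acetone–H2O, rt
Reagents that add atoms: N-methylmorpholine N-oxide C[N+]1([O-])CCOCC1; water O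
Why: Catalytic OsO4 syn-dihydroxylation of the only remaining alkene should occur on the α face, away from the axial C10 methyl, giving the 7α,8α-diol with the C8 methyl β.

Step 11
Reactants: 19 keto diol
Product: 20 bis(triethylsilyl) ether
Conditions: Et3SiOTf (3 equiv), 2,6-lutidine, CH2Cl2, −78 to 0 °C
Reagents that add atoms: triethylsilyl trifluoromethanesulfonate CC[Si](CC)(CC)OS(=O)(=O)C(F)(F)F
Why: Silyl triflate silylation protects both the secondary and the tertiary hydroxyl under non-acidic conditions, which avoids the internal ketal that the 7,8-diol would form with the C13 ketone under acid.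

Step 12
Reactants: 20 bis(triethylsilyl) ether
Product: 22 enol triflate, via potassium enolate 21 (not isolated)
Conditions: KN(SiMe3)2, THF, −78 °C; PhNTf2, −78 to 0 °C
Reagents that add atoms: N-phenylbis(trifluoromethanesulfonimide) O=S(=O)(N(c1ccccc1)S(=O)(=O)C(F)(F)F)C(F)(F)F; potassium bis(trimethylsilyl)amide [K+].C[Si](C)(C)[N-][Si](C)(C)C (potassium only in 21)
Why: Kinetic deprotonation of the methyl ketone at the methyl group and O-triflation (enol triflate formation) should give the terminal enol triflate, the C19 ester having no α-hydrogen.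

Step 13
Reactants: 22 enol triflate
Product: 23 diene ester
Conditions: CH2=CHSnBu3, Pd(PPh3)4 (5 mol%), LiCl, THF, 65 °C
Reagents that add atoms: tributyl(vinyl)stannane C=C[Sn](CCCC)(CCCC)CCCC
Why: Stille coupling of the enol triflate with the vinylstannane builds the 2-substituted buta-1,3-diene only after hydrogenation and dihydroxylation are finished.

Step 14
Reactants: 23 diene ester
Product: 24 C19 alcohol
Conditions: LiAlH4, THF, 0 °C to rt
Reagents that add atoms: none
Why: Hydride reduction of the hindered axial ester to the neopentyl alcohol should leave the silyl ethers and the diene untouched.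

Step 15
Reactants: 25 p-coumaric acid
Product: 27 silyl-protected coumaric acid, via bis-silyl derivative 26 (not isolated)
Conditions: tBuMe2SiCl (2.2 equiv), imidazole, DMF, rt; AcOH–THF–H2O, rt
Reagents that add atoms: tert-butyldimethylsilyl chloride CC(C)(C)[Si](C)(C)Cl
Why: Silylation of phenol and acid followed by selective hydrolysis of the labile silyl ester is the usual way to an O-silylated hydroxycinnamic acid.

Step 16
Reactants: 24 C19 alcohol; 27 silyl-protected coumaric acid
Product: 28 protected coumarate ester
Conditions: EDC·HCl, DMAP, CH2Cl2, rt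
Reagents that add atoms: none
Why: Carbodiimide/DMAP (Steglich) esterification acylates the only free hydroxyl, the primary C19 alcohol, without touching the (E)-alkene.

Step 17
Reactants: 28 protected coumarate ester
Product: 29 target CNP0254560.2
Conditions: Bu4NF (4 equiv), AcOH (4 equiv), THF, 0 °C to rt
Reagents that add atoms: none
Why: Buffered fluoride desilylation should remove the aryl silyl ether and both triethylsilyl ethers in one operation while sparing the ester and the diene.

Compound list
1 | (R)-(−)-carvone | CC1=CC[C@H](CC1=O)C(C)=C | starting material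
2 | lithium cross-conjugated dienolate of 1 | CC1=CC[C@H](C=C1[O-])C(C)=C.[Li+] | intermediate
3 | trans-6-methylcarvone, (5R,6S)-2,6-dimethyl-5-(prop-1-en-2-yl)cyclohex-2-en-1-one (minor cis epimer carried along) | CC1=CC[C@H]([C@H](C)C1=O)C(C)=C | intermediate
4 | lithium enolate of 3 | CC1=CC[C@H](C(C)=C1[O-])C(C)=C.[Li+] | intermediate
5 | trimethylsilyl dienol ether of 3 | CC1=CC[C@H](C(C)=C1O[Si](C)(C)C)C(C)=C | intermediate
6 | 6-(dimethoxymethyl)-2,6-dimethyl-5-(prop-1-en-2-yl)cyclohex-2-en-1-one, CH(OMe)2 trans and CH3 cis to the isopropenyl group | O=C1C(C)=CC[C@@H](C(C)=C)[C@]1(C)C(OC)OC | intermediate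
7 | 6-(dimethoxymethyl)-2,6-dimethyl-1-methylidene-5-(prop-1-en-2-yl)cyclohex-2-ene, same relative configuration | C=C1C(C)=CC[C@@H](C(C)=C)[C@]1(C)C(OC)OC | intermediate
8 | B-alkyl-9-BBN from hydroboration of the isopropenyl group of 7 | C=C1C(C)=CC[C@@H](C(C)CB2C3CCCC2CCC3)[C@]1(C)C(OC)OC | intermediate
9 | 2-[6-(dimethoxymethyl)-4,6-dimethyl-5-methylidenecyclohex-3-en-1-yl]propan-1-ol | C=C1C(C)=CC[C@@H](C(C)CO)[C@]1(C)C(OC)OC | intermediate
10 | 2-[6-(dimethoxymethyl)-4,6-dimethyl-5-methylidenecyclohex-3-en-1-yl]propanal | C=C1C(C)=CC[C@@H](C(C)C=O)[C@]1(C)C(OC)OC | intermediate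
11 | methyl 2-[6-(dimethoxymethyl)-4,6-dimethyl-5-methylidenecyclohex-3-en-1-yl]propanoate | C=C1C(C)=CC[C@@H](C(C)C(=O)OC)[C@]1(C)C(OC)OC | intermediate
12 | methyl 2-(6-formyl-4,6-dimethyl-5-methylidenecyclohex-3-en-1-yl)propanoate, formyl trans and ring CH3 cis to the propanoate side chain | C=C1C(C)=CC[C@@H](C(C)C(=O)OC)[C@]1(C)C=O | intermediate
13 | lithium ester enolate of 12 | C=C1C(C)=CC[C@@H](C(C)=C([O-])OC)[C@]1(C)C=O.[Li+] | intermediate
14 | Michael adduct ylide, C4 quaternary with CH2–CH=PPh3 | C=C1C(C)=CC[C@@H]([C@@](C)(C(=O)OC)CC=P(c2ccccc2)(c2ccccc2)c2ccccc2)[C@]1(C)C=O | intermediate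
15 | methyl 12,13,14,15,16-pentanorlabda-1,7,9(11)-trien-19-oate (4α-CH3, 4β-CO2Me, 5α-H, 10β-CH3) | C=C1C(C)=CC[C@H]2[C@@](C)(C(=O)OC)CC=C[C@@]21C | intermediate
16 | C11 B-alkyl-9-BBN of 15 (9α-H) | C1CC2CCCC(C1)B2C[C@H]1C(C)=CC[C@H]2[C@@](C)(C(=O)OC)CC=C[C@@]21C | intermediate
17 | methyl 13-oxo-14,15-dinorlabda-1,7-dien-19-oate (9α-H) | CC(=O)CC[C@H]1C(C)=CC[C@H]2[C@@](C)(C(=O)OC)CC=C[C@@]21C | intermediate
18 | methyl 13-oxo-14,15-dinorlabd-7-en-19-oate | CC(=O)CC[C@H]1C(C)=CC[C@H]2[C@@](C)(C(=O)OC)CCC[C@@]21C | intermediate
19 | methyl 7α,8α-dihydroxy-13-oxo-14,15-dinorlabdan-19-oate | CC(=O)CC[C@H]1[C@](C)(O)[C@H](O)C[C@H]2[C@@](C)(C(=O)OC)CCC[C@@]21C | intermediate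
20 | methyl 13-oxo-7α,8α-bis(triethylsilyloxy)-14,15-dinorlabdan-19-oate | CC(=O)CC[C@H]1[C@](C)(O[Si](CC)(CC)CC)[C@H](O[Si](CC)(CC)CC)C[C@H]2[C@@](C)(C(=O)OC)CCC[C@@]21C | intermediate
21 | potassium C13–C16 enolate of 20 | [K+].C=C([O-])CC[C@H]1[C@](C)(O[Si](CC)(CC)CC)[C@H](O[Si](CC)(CC)CC)C[C@H]2[C@@](C)(C(=O)OC)CCC[C@@]21C | intermediate
22 | methyl 13-(trifluoromethanesulfonyloxy)-7α,8α-bis(triethylsilyloxy)-14,15-dinorlabd-13(16)-en-19-oate | C=C(OS(=O)(=O)C(F)(F)F)CC[C@H]1[C@](C)(O[Si](CC)(CC)CC)[C@H](O[Si](CC)(CC)CC)C[C@H]2[C@@](C)(C(=O)OC)CCC[C@@]21C | intermediate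
23 | methyl 7α,8α-bis(triethylsilyloxy)labda-13(16),14-dien-19-oate | C=CC(=C)CC[C@H]1[C@](C)(O[Si](CC)(CC)CC)[C@H](O[Si](CC)(CC)CC)C[C@H]2[C@@](C)(C(=O)OC)CCC[C@@]21C | intermediate
24 | 7α,8α-bis(triethylsilyloxy)labda-13(16),14-dien-19-ol | C=CC(=C)CC[C@H]1[C@](C)(O[Si](CC)(CC)CC)[C@H](O[Si](CC)(CC)CC)C[C@H]2[C@@](C)(CO)CCC[C@@]21C | intermediate
25 | p-coumaric acid, (E)-4-hydroxycinnamic acid | OC(=O)/C=C/c1ccc(O)cc1 | starting material
26 | tert-butyldimethylsilyl (E)-4-(tert-butyldimethylsilyloxy)cinnamate | CC(C)(C)[Si](C)(C)OC(=O)/C=C/c1ccc(O[Si](C)(C)C(C)(C)C)cc1 | intermediate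
27 | (E)-4-(tert-butyldimethylsilyloxy)cinnamic acid | OC(=O)/C=C/c1ccc(O[Si](C)(C)C(C)(C)C)cc1 | intermediate
28 | 7α,8α-bis(triethylsilyloxy)labda-13(16),14-dien-19-yl (E)-4-(tert-butyldimethylsilyloxy)cinnamate | C=CC(=C)CC[C@H]1[C@](C)(O[Si](CC)(CC)CC)[C@H](O[Si](CC)(CC)CC)C[C@H]2[C@@](C)(COC(=O)/C=C/c3ccc(O[Si](C)(C)C(C)(C)C)cc3)CCC[C@@]21C | intermediate
29 | CNP0254560.2, 7α,8α-dihydroxylabda-13(16),14-dien-19-yl (E)-4-hydroxycinnamate | C=CC(=C)CC[C@H]1[C@](C)(O)[C@H](O)C[C@H]2[C@@](C)(COC(=O)/C=C/c3ccc(O)cc3)CCC[C@@]21C | target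

Total step count: 17. Longest linear sequence: 16 steps (steps 1–14, 16 and 17).

Steps most likely to fail

Step 7. What may go wrong: the amide base may add to or reduce the aldehyde before the hindered ester is enolised; the tetrasubstituted enolate may add only slowly to the poorly soluble phosphonium salt, which leaves time for intermolecular aldol addition; and facial discrimination at C4 may be incomplete. Fallback (stepwise, with no carbonyl electrophile present when the enolate is made): from 12, Wittig methylenation (Ph3P=CH2, THF, 0 °C) should give methyl 2-(4,6-dimethyl-5-methylidene-6-vinylcyclohex-3-en-1-yl)propanoate F1. Enolisation with KN(SiMe3)2 (THF, −78 °C) and C-allylation with allyl iodide, under the same allylic-strain control, should give the quaternary allyl ester F2. Ring-closing metathesis with second-generation Grubbs catalyst (CH2Cl2, 40 °C) between the C10 vinyl and the C4 allyl group should close ring A at C1=C2 and come back to the route at 15.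

Step 8. What may go wrong: migration of the hindered, β-branched alkyl group from boron to the bromoacetone enolate may be slow relative to protonolysis of the borane or self-condensation of the haloketone. Fallback: from 15, the same hydroboration followed by NaOH/H2O2 should give the C11 alcohol F3. Iodination (I2, PPh3, imidazole, CH2Cl2) should give the iodide F4. Alkylation of lithiated acetone N,N-dimethylhydrazone (LiN(iPr)2, THF, −78 to 0 °C) should give the hydrazone F5, and hydrolysis with aqueous oxalic acid comes back to the route at 17.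

Step 4. What may go wrong: loss of chemoselectivity, with 9-BBN also adding to the exocyclic methylene of the conjugated diene. Fallback (hydroborate before the second 1,1-disubstituted alkene exists): from 6, excess 9-BBN followed by NaOH/H2O2 should reduce the enone carbonyl and hydroborate the isopropenyl group to give the diol F6. Oxidation with (C5H5NH)2Cr2O7 and MeOH in DMF should return the allylic alcohol to the enone and convert the primary alcohol into the methyl ester, giving the keto ester F7. Ketone-selective, ester-tolerant Takai–Lombardo methylenation (Zn, CH2Br2, TiCl4, THF) comes back to the route at 11.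

Further compounds
F1 | step 7 | methyl 2-(4,6-dimethyl-5-methylidene-6-vinylcyclohex-3-en-1-yl)propanoate | C=C1C(C)=CC[C@@H](C(C)C(=O)OC)[C@]1(C)C=C
F2 | step 7 | methyl 2-(4,6-dimethyl-5-methylidene-6-vinylcyclohex-3-en-1-yl)-2-methylpent-4-enoate | C=C1C(C)=CC[C@@H]([C@@](C)(C(=O)OC)CC=C)[C@]1(C)C=C
F3 | step 8 | methyl 11-hydroxy-12,13,14,15,16-pentanorlabda-1,7-dien-19-oate | OC[C@H]1C(C)=CC[C@H]2[C@@](C)(C(=O)OC)CC=C[C@@]21C
F4 | step 8 | methyl 11-iodo-12,13,14,15,16-pentanorlabda-1,7-dien-19-oate | IC[C@H]1C(C)=CC[C@H]2[C@@](C)(C(=O)OC)CC=C[C@@]21C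
F5 | step 8 | N,N-dimethylhydrazone of 17 | CN(C)N=C(C)CC[C@H]1C(C)=CC[C@H]2[C@@](C)(C(=O)OC)CC=C[C@@]21C
F6 | step 4 | 2-[6-(dimethoxymethyl)-5-hydroxy-4,6-dimethylcyclohex-3-en-1-yl]propan-1-ol | OC1C(C)=CC[C@@H](C(C)CO)[C@]1(C)C(OC)OC
F7 | step 4 | methyl 2-[6-(dimethoxymethyl)-4,6-dimethyl-5-oxocyclohex-3-en-1-yl]propanoate | O=C1C(C)=CC[C@@H](C(C)C(=O)OC)[C@]1(C)C(OC)OC
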